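Ring B carries a C7=C8 double bond whose C8 bears carbon (C17) and lies between the C6 methylene and the C9 methine. Deleting C7 contracts ring B to a cyclopentanone (C5, C6, C8, C9, C10), that is a trans-hydrindan-8-one whose quaternary C10 and C9 oxygen handle map onto (R)-Hajos–Parrish ketone. In the forward direction TMSCHN2 with Sc(OTf)3 inserts C7 between C6 and C8 in one operation, enlarges the five-membered ring to ring B and delivers a regiodefined C7=C8 silyl enol ether. Its precursor is the 3-O-TBS trans-hydrindan-8-one that already holds the complete C11–C15 ester chain at C9.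

Key step: step 13

Remark (numbering): labdane numbers are used for every bicyclic compound, also for the hydrindanes, in which C7 is absent and C6 is bonded to C8. The face of the bicycle that carries the C10 methyl (C20) is called the methyl face, the other one the open face.
Remark (chemistry): after the key step the sulfonate oxygen sits on C8 and C7 is the CH end of the olefin. Since no decalone is passed, C9 must already be correct in 18.
Assumption: 1 and 11 are bought as single enantiomers.

Step 1
Reactants: 1 (R)-Hajos–Parrish ketone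
Product: 2 C9 ethylene ketal of 1 (C3 enone untouched)
Conditions: (TMSOCH2)2 (1.2 equiv), TMSOTf (5 mol %), CH2Cl2, −78 → −20 °C; pyridine quench
Reagents that add atoms: 1,2-bis(trimethylsilyloxy)ethane, C[Si](C)(C)OCCO[Si](C)(C)C
Why: Noyori ketalisation: under TMSOTf catalysis at low temperature a saturated ketone is dioxolanated much faster than a conjugated enone, the selectivity known for the 17-ketone of androst-4-ene-3,17-dione, and C10 is not touched.

Step 2
Reactants: 2 C9 ethylene ketal
Product: 4 4,4-dimethyl-5(6)-en-3-one C9 ketal, via 4-monomethyl ketone 3 (not isolated)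
Conditions: KOtBu (3 equiv), t-BuOH/THF, rt; MeI (4 equiv), 0 °C → rt
Reagents that add atoms: iodomethane, IC
Why: Deconjugative α,α-dialkylation of an enone under equilibrating conditions: deprotonation at C6 lets C4 be methylated, a second round through 3 makes C4 quaternary, and the olefin is thereby locked at C5=C6.

Step 3
Reactants: 4 4,4-dimethyl-5(6)-en-3-one C9 ketal
Product: 5 3-alcohol (hydroxyl equatorial, on the methyl face)
Conditions: NaBH4, MeOH, 0 °C
Reagents that add atoms: none
Why: Borohydride reduction of a 4,4-dimethyl-3-ketone: hydride enters axially from the open face, away from C20 and the axial C4 methyl, so the new C3 centre carries an equatorial hydroxyl on the methyl face, as in 4,4-dimethyl-3-oxo steroids.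

Step 4
Reactants: 5 3-alcohol
Product: 6 3-O-TBS ether
Conditions: TBSCl (2 equiv), imidazole (4 equiv), DMAP (cat.), DMF, 50 °C
Reagents that add atoms: tert-butyldimethylsilyl chloride, CC(C)(C)[Si](C)(C)Cl
Why: Imidazole-mediated silylation of a secondary alcohol, warmed because C3 is neopentylic; ketal and olefin are inert to these mildly basic conditions.

Step 5
Reactants: 6 3-O-TBS ether
Product: 7 trans-hydrindane C9 ketal (H5 on the open face)
Conditions: H2 (10 bar), 10% Pd/C, EtOAc, rt
Reagents that add atoms: none
Why: Heterogeneous catalytic syn-hydrogenation: C20 and the axial C4 methyl screen the methyl face of the cyclopentene bond, so hydrogen should arrive on the open face and set H5 anti to C20 (trans ring fusion), as steroidal 14-enes do with respect to C18.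

Step 6
Reactants: 7 trans-hydrindane C9 ketal
Product: 8 3-O-TBS trans-hydrindan-9-one
Conditions: PPTS (0.3 equiv), acetone/H2O 10:1, 60 °C
Reagents that add atoms: water, O
Why: Mild acid-catalysed ketal hydrolysis; the hindered secondary TBS ether tolerates PPTS, and neither carbon next to the freed C9 carbonyl is a stereocentre that could epimerise (C8 is CH2, C10 is quaternary).

Step 7
Reactants: 8 trans-hydrindan-9-one
Product: 10 C9 enol triflate (8-ene), via potassium enolate 9 (not isolated)
Conditions: KN(SiMe3)2 (1.2 equiv), THF, −78 °C; PhNTf2 (1.3 equiv), −78 → 0 °C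
Reagents that add atoms: N-phenylbis(trifluoromethanesulfonimide), O=S(=O)(N(c1ccccc1)S(=O)(=O)C(F)(F)F)C(F)(F)F
Why: Enolate O-triflation: with C10 quaternary, 8 can enolise only toward C8, so 9 and hence 10 form as single regioisomers, in the manner of steroid 17-ketones.

Step 8
Reactants: 11 methyl hydrogen (R)-3-methylglutarate
Product: 12 methyl (R)-5-hydroxy-3-methylpentanoate
Conditions: BH3·THF (1.1 equiv), THF, −10 → 0 °C; aq. NaHCO3 work-up
Reagents that add atoms: none
Why: Chemoselective borane reduction of a carboxylic acid beside an ester; C13 (β to both carbonyls) is not affected, and the low temperature and neutral work-up hold back lactonisation.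

Step 9
Reactants: 12 methyl (R)-5-hydroxy-3-methylpentanoate
Product: 13 methyl (S)-5-iodo-3-methylpentanoate (same spatial arrangement, descriptor changes by priority)
Conditions: I2, PPh3, imidazole, CH2Cl2, 0 °C
Reagents that add atoms: iodine, [I][I]
Why: Appel-type iodination (PPh3/I2/imidazole) converts the primary alcohol by SN2 displacement under near-neutral conditions without touching ester or C13.

Step 10
Reactants: 10 C9 enol triflate; 13 methyl (S)-5-iodo-3-methylpentanoate
Product: 15 9-alkylhydrind-8-ene carrying the C11–C15 ester chain, via alkylzinc iodide 14 (not isolated)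
Conditions: 13, Zn dust, LiCl, THF, 40 °C; then 10, PdCl2(dppf) (5 mol %), THF, 50 °C
Reagents that add atoms: none
Why: Negishi sp2–sp3 cross-coupling: zinc inserts into the primary C–I bond without harming the ester, and the wide-bite-angle dppf ligand speeds reductive elimination over β-hydride elimination at the hindered but steroid-like C9 triflate.

Step 11
Reactants: 15 9-alkylhydrind-8-ene
Product: 17 hydrindan-8-ol (H9 and 8-OH on the open face), via C8 alkylborane 16 (not isolated)
Conditions: BH3·THF (1.5 equiv), THF, 0 °C → rt; then NaBO3·4H2O, THF/H2O, rt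
Reagents that add atoms: sodium perborate, [Na+].[O-]OB=O
Why: Brown hydroboration–oxidation: boron goes to the less substituted C8 and the syn addition occurs on the open face opposite C20, which places H9 anti to C20 (chain pseudo-equatorial) and the C8 oxygen on the open face, while the fast olefin addition outruns ester reduction and perborate spares the ester.

Step 12
Reactants: 17 hydrindan-8-ol
Product: 18 3-O-TBS trans-hydrindan-8-one with the C9 chain (ring B lacking C7)
Conditions: Dess–Martin periodinane (1.3 equiv), CH2Cl2, rt
Reagents that add atoms: none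
Why: Dess–Martin oxidation under nearly neutral conditions removes the C8 carbinol centre and leaves C9 alone, whose pseudo-equatorial chain is in any case the arrangement favoured at equilibrium (compare 17β-alkyl-16-oxo steroids).

Step 13
Reactants: 18 trans-hydrindan-8-one; 19 (trimethylsilyl)diazomethane
Product: 22 decalin C8 trimethylsilyl enol ether (7-ene), via diazonium alkoxide 20 (not isolated), via alpha-silyl ketone 21 (not isolated)
Conditions: 19 (1.5 equiv, 2 M in hexanes), Sc(OTf)3 (15 mol %), CH2Cl2, −40 → 0 °C; filtration through Et3N-deactivated silica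
Reagents that add atoms: (trimethylsilyl)diazomethane 19, C[Si](C)(C)C=[N+]=[N-]
Why: Sc(OTf)3 activates the C8 carbonyl of 18, the diazo carbon of 19 adds from the open face to give diazonium alkoxide 20, and loss of N2 is coupled to a 1,2-shift of the C6 methylene onto that carbon, which thereby becomes C7 of alpha-silyl ketone 21; a scandium-assisted 1,3-Brook (carbon-to-oxygen) silyl shift then gives 22. The closest known reaction type is the Lewis-acid-catalysed Büchner–Curtius–Schlotterbeck (Tiffeneau–Demjanov-like) homologation of cycloalkanones with TMSCHN2, for which capture as the enol silane under Sc(OTf)3 is established. Ring B is not closed by a cyclisation: it arises by migratory enlargement of the five-membered ring, the C6–C8 bond being exchanged for C6–C7 and C7–C8. No stereocentre is created, since C7 of 21 ends as an sp2 carbon, C6 is not stereogenic, and C5, C9 and C10 are spectators. The step needs migration of CH2-6 in preference to CH-9, which is secured by the bulky silyl group of 20 turning away from the C9 chain and quaternary C10, so that the C6–C8 bond lies antiperiplanar to the departing N2. The silyl shift masks the new ketone against a second homologation and fixes the olefin at C7=C8, while ester and TBS ether are inert to the neutral diazoalkane.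

Step 14
Reactants: 22 C8 trimethylsilyl enol ether
Product: 24 C8 enol triflate (7-ene), via caesium enolate 23 (not isolated)
Conditions: CsF (3 equiv, dried), PhNTf2 (1.5 equiv), DME, rt
Reagents that add atoms: N-phenylbis(trifluoromethanesulfonimide), O=S(=O)(N(c1ccccc1)S(=O)(=O)C(F)(F)F)C(F)(F)F
Why: Fluoride-induced cleavage of the O–Si bond frees the regiodefined enolate 23, which PhNTf2 present in the flask triflates on oxygen at C8 before proton exchange can move the double bond or touch C9, and no strong base meets the ester.

Step 15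
Reactants: 24 C8 enol triflate
Product: 25 3-O-TBS ether of the target (C8–CH2OH, 7-ene)
Conditions: Bu3SnCH2OH (2 equiv), Pd(PPh3)4 (10 mol %), LiCl (6 equiv), 1,4-dioxane, 100 °C
Reagents that add atoms: (tributylstannyl)methanol, CCCC[Sn](CO)(CCCC)CCCC
Why: Stille coupling (hydroxymethyl transfer from tin to an alkenyl triflate, chloride-assisted): the neutral conditions keep ester, TBS ether and C9 intact, and the new C8–C17 bond forms exactly where the triflate stood.

Step 16
Reactants: 25 3-O-TBS ether of the target
Product: 26 CNP0313905.1, methyl (3R,5S,9S,10S,13R)-3,17-dihydroxylabd-7-en-15-oate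
Conditions: HF·pyridine, pyridine/THF, 0 °C → rt
Reagents that add atoms: none
Why: Fluoride-driven desilylation: buffered HF·pyridine cleaves the hindered C3 silyl ether with retention at C3 and is too mild to hydrolyse the ester or ionise the allylic alcohol.

Compound list
1 | (R)-Hajos–Parrish ketone, (7aR)-7a-methyl-2,3,7,7a-tetrahydro-1H-indene-1,5(6H)-dione | O=C1CCC2=CC(=O)CC[C@@]12C | starting material
2 | C9 ethylene ketal of 1 | C13(OCCO3)CCC2=CC(=O)CC[C@@]12C | intermediate
3 | 4-monomethyl-5(6)-en-3-one C9 ketal (C4 epimers, not isolated) | C13(OCCO3)CC=C2C(C)C(=O)CC[C@@]12C | intermediate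
4 | 4,4-dimethyl-5(6)-en-3-one C9 ketal | C13(OCCO3)CC=C2C(C)(C)C(=O)CC[C@@]12C | intermediate
5 | 3-alcohol, OH equatorial on the methyl face | C13(OCCO3)CC=C2C(C)(C)[C@H](O)CC[C@@]12C | intermediate
6 | 3-O-TBS ether of 5 | C13(OCCO3)CC=C2C(C)(C)[C@H](O[Si](C)(C)C(C)(C)C)CC[C@@]12C | intermediate
7 | trans-hydrindane C9 ketal, H5 anti to C20 | C13(OCCO3)CC[C@@H]2C(C)(C)[C@H](O[Si](C)(C)C(C)(C)C)CC[C@@]12C | intermediate
8 | 3-O-TBS trans-hydrindan-9-one | O=C1CC[C@@H]2C(C)(C)[C@H](O[Si](C)(C)C(C)(C)C)CC[C@@]12C | intermediate
9 | potassium C8=C9 enolate of 8 (not isolated) | [K+].[O-]C1=CC[C@@H]2C(C)(C)[C@H](O[Si](C)(C)C(C)(C)C)CC[C@@]12C | intermediate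
10 | C9 enol triflate (8-ene) | O=S(=O)(OC1=CC[C@@H]2C(C)(C)[C@H](O[Si](C)(C)C(C)(C)C)CC[C@@]12C)C(F)(F)F | intermediate
11 | methyl hydrogen (R)-3-methylglutarate | COC(=O)C[C@H](C)CC(=O)O | starting material
12 | methyl (R)-5-hydroxy-3-methylpentanoate | COC(=O)C[C@H](C)CCO | intermediate
13 | methyl (S)-5-iodo-3-methylpentanoate | COC(=O)C[C@H](C)CCI | intermediate
14 | (S)-5-methoxy-3-methyl-5-oxopentylzinc iodide (not isolated) | COC(=O)C[C@H](C)CC[Zn]I | intermediate
15 | 9-alkylhydrind-8-ene with the (13R) ester chain | COC(=O)C[C@H](C)CCC1=CC[C@@H]2C(C)(C)[C@H](O[Si](C)(C)C(C)(C)C)CC[C@@]12C | intermediate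
16 | C8 alkylborane, B and H9 on the open face (not isolated) | COC(=O)C[C@H](C)CC[C@@H]1[C@@H](B)C[C@@H]2C(C)(C)[C@H](O[Si](C)(C)C(C)(C)C)CC[C@@]12C | intermediate
17 | hydrindan-8-ol, OH and H9 on the open face | COC(=O)C[C@H](C)CC[C@@H]1[C@@H](O)C[C@@H]2C(C)(C)[C@H](O[Si](C)(C)C(C)(C)C)CC[C@@]12C | intermediate
18 | 3-O-TBS trans-hydrindan-8-one with the C9 chain (key-step precursor) | COC(=O)C[C@H](C)CC[C@@H]1C(=O)C[C@@H]2C(C)(C)[C@H](O[Si](C)(C)C(C)(C)C)CC[C@@]12C | intermediate
19 | (trimethylsilyl)diazomethane | C[Si](C)(C)C=[N+]=[N-] | starting material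
20 | diazonium alkoxide adduct at C8, new carbon on the open face, its own configuration undefined (not isolated) | COC(=O)C[C@H](C)CC[C@@H]1[C@@]([O-])(C([Si](C)(C)C)[N+]#N)C[C@@H]2C(C)(C)[C@H](O[Si](C)(C)C(C)(C)C)CC[C@@]12C | intermediate
21 | 7-trimethylsilyl-8-decalone, C7 configuration of no consequence (not isolated) | COC(=O)C[C@H](C)CC[C@@H]1C(=O)C([Si](C)(C)C)C[C@@H]2C(C)(C)[C@H](O[Si](C)(C)C(C)(C)C)CC[C@@]12C | intermediate
22 | decalin C8 trimethylsilyl enol ether, 7-ene (key-step product) | COC(=O)C[C@H](C)CC[C@@H]1C(O[Si](C)(C)C)=CC[C@@H]2C(C)(C)[C@H](O[Si](C)(C)C(C)(C)C)CC[C@@]12C | intermediate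
23 | caesium C7=C8 enolate (not isolated) | [Cs+].COC(=O)C[C@H](C)CC[C@@H]1C([O-])=CC[C@@H]2C(C)(C)[C@H](O[Si](C)(C)C(C)(C)C)CC[C@@]12C | intermediate
24 | C8 enol triflate, 7-ene | COC(=O)C[C@H](C)CC[C@@H]1C(OS(=O)(=O)C(F)(F)F)=CC[C@@H]2C(C)(C)[C@H](O[Si](C)(C)C(C)(C)C)CC[C@@]12C | intermediate
25 | 3-O-TBS ether of the target | COC(=O)C[C@H](C)CC[C@@H]1C(CO)=CC[C@@H]2C(C)(C)[C@H](O[Si](C)(C)C(C)(C)C)CC[C@@]12C | intermediate
26 | CNP0313905.1, methyl (3R,5S,9S,10S,13R)-3,17-dihydroxylabd-7-en-15-oate | COC(=O)C[C@H](C)CC[C@@H]1C(CO)=CC[C@@H]2C(C)(C)[C@H](O)CC[C@@]12C | target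

Total step count: 16. Longest linear sequence: 14 (steps 1–7 and 10–16). Steps 8 and 9 build the side chain in parallel.

Steps most likely to fail

Step 13 (key step). Three processes could go wrong:
- The C9 methine migrates in competition with the C6 methylene.
- The alkoxide closes onto the diazonium carbon.
- The silyl group is lost before its shift to oxygen, which would expose the ketone to a second homologation and erase the regiochemical marker.

The fallback sets out from 18 and comes back at 24. It lets enolate regiochemistry, not migratory aptitude, decide where C7 enters.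
- Kinetic deprotonation of 18 at the unhindered C6 methylene (LiN(i-Pr)2, 1.05 equiv, THF, −78 °C, TMSCl present) would pass through the lithium C6=C8 enolate F1 to the C6=C8 trimethylsilyl enol ether F2.
- Simmons–Smith cyclopropanation (Et2Zn, CH2I2, CH2Cl2, 0 °C) on the open face would give the siloxycyclopropane F3, whose new CH2 is C7.
- FeCl3 in DMF at 0 °C would cleave the internal C6–C8 bond (Saegusa-type oxidative ring enlargement) to the 6-chloro-8-decalone F4.
- NaOAc in MeOH would eliminate it to the 6-en-8-one F5.
- Conjugate reduction with LiBH(s-Bu)3 in THF at −78 °C would give the lithium C7=C8 enolate F6, which PhNTf2 traps as 24.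

Step 5. Hydrogen uptake may be sluggish at the trisubstituted olefin flanked by two quaternary carbons. Facial selectivity may also erode through double-bond migration on the metal surface. The fallback sets out from 6 and comes back at 7. It replaces surface syn-addition by a stepwise radical hydrogen-atom-transfer reduction (Mn(dpm)3 cat., PhSiH3, t-BuOOH, i-PrOH, rt). There the olefin need not lie flat on a catalyst, and the tertiary C5 radical is capped from the face away from C20 and the axial C4 methyl. This detour makes no new compound (F0).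

Step 15. Transfer of the hydroxymethyl group from tin to the hindered C8–palladium centre may be slow, so that reduction of the triflate or butyl transfer competes. The fallback sets out from 24 and comes back at 25. It builds C17 from carbon monoxide instead of tin-bound CH2OH.
- Palladium-catalysed reductive carbonylation (CO 1 atm, Bu3SnH added slowly, Pd(PPh3)4, LiCl, THF, 50 °C) would give the 7-en-17-al F7.
- Luche reduction (NaBH4, CeCl3·7H2O, MeOH, 0 °C) would reduce only the enal and leave the ester.

Further compounds
F1 | step 13 | lithium C6=C8 enolate of 18 | [Li+].COC(=O)C[C@H](C)CC[C@@H]1C([O-])=C[C@@H]2C(C)(C)[C@H](O[Si](C)(C)C(C)(C)C)CC[C@@]12C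
F2 | step 13 | C6=C8 trimethylsilyl enol ether of 18 | COC(=O)C[C@H](C)CC[C@@H]1C(O[Si](C)(C)C)=C[C@@H]2C(C)(C)[C@H](O[Si](C)(C)C(C)(C)C)CC[C@@]12C
F3 | step 13 | siloxycyclopropane, CH2 (C7) bridging C6 and C8 on the open face | COC(=O)C[C@H](C)CC[C@@H]1[C@@]3(O[Si](C)(C)C)C[C@H]3[C@@H]2C(C)(C)[C@H](O[Si](C)(C)C(C)(C)C)CC[C@@]12C
F4 | step 13 | 6-chloro-8-decalone (C6 configuration undefined) | COC(=O)C[C@H](C)CC[C@@H]1C(=O)CC(Cl)[C@@H]2C(C)(C)[C@H](O[Si](C)(C)C(C)(C)C)CC[C@@]12C
F5 | step 13 | decal-6-en-8-one | COC(=O)C[C@H](C)CC[C@@H]1C(=O)C=C[C@@H]2C(C)(C)[C@H](O[Si](C)(C)C(C)(C)C)CC[C@@]12C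
F6 | step 13 | lithium C7=C8 enolate | [Li+].COC(=O)C[C@H](C)CC[C@@H]1C([O-])=CC[C@@H]2C(C)(C)[C@H](O[Si](C)(C)C(C)(C)C)CC[C@@]12C
F0 | step 5 | none | none
F7 | step 15 | 3-O-TBS 7-en-17-al | COC(=O)C[C@H](C)CC[C@@H]1C(C=O)=CC[C@@H]2C(C)(C)[C@H](O[Si](C)(C)C(C)(C)C)CC[C@@]12C
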